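If the second intermediate can either meet the open intermediate or meet another of its kind, the split between target and homo product at any moment is a ratio of two rates, and that ratio still holds the two concentrations, which change as the flask runs. Substrate opens reversibly to the open intermediate, partner releases the second intermediate, the two couple to target, and partner can also attack target.

| flask | substrate | partner | time | remark | temperature |
|---|---|---|---|---|---|
| grey | 0.25 M | 0.275 M | 10 h | everything together at the start at −25 °C, warmed to 5 °C at 6.0 h |  |
| amber | 0.25 M (fed, over 6.0 h) | 0.275 M | 10 h | the addition at −25 °C, then warmed to 5 °C; the feed brings no volume worth counting |  |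
| violet | 0.25 M (fed, over 6.0 h) | 0.275 M | 10 h | all else is in the flask from the start; the feed brings no volume worth counting | 5 °C |
| blue | 0.25 M (in portions, 4, over 6.0 h) | 0.275 M | 10 h | first portion at the start, last at 6.0 h | 5 °C |
| ochre | 0.25 M | 0.275 M (fed, over 6.0 h) | 10 h | all else is in the flask from the start; the feed brings no volume worth counting | 5 °C |
| green | 0.25 M (fed, over 40 min) | 0.275 M | 10 h | all else is in the flask from the start; the feed brings no volume worth counting | 5 °C |

* the best flask by amount of target, in percent of the substrate charged; "all alike" if 1.5 percentage points covers them all (grey / amber / violet / blue / ochre / green / all alike)
* amount of target at the end, in percent of the substrate charged, grey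
* amount of target at the end, in percent of the substrate charged, amber
* amount of target at the end, in percent of the substrate charged, violet
* amount of target at the end, in percent of the substrate charged, blue
* amount of target at the end, in percent of the substrate charged, ochre
* amount of target at the end, in percent of the substrate charged, green

- for a step with 2 of a species take k times the square, and two of it per event
- at 5 °C the constants are as listed, elsewhere as the activation energies and enthalpies make them

    substrate ⇌ open intermediate (K1 = 4.7, k1 = 8.3 × 10⁻⁵ /s, Ea1 = 89.0 kJ/mol, ΔH1 = −47.0 kJ/mol)
    open intermediate + second intermediate → target (k2 = 2.7 × 10⁻⁴ /M/s, Ea2 = 72.0 kJ/mol)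
    partner + target → over-reaction product (k3 = 1.4 × 10⁻⁴ /M/s, Ea3 = 57.0 kJ/mol)
    2 second intermediate → homo product (k4 = 3.3 × 10⁻⁴ /M/s, Ea4 = 75.0 kJ/mol)
    partner → second intermediate (k5 = 8.9 × 10⁻⁵ /s, Ea5 = 94.0 kJ/mol)
    (constants at 5 °C)

Let both intermediates stand at the same fraction of their charges. Coupling, with constant 2.7 × 10⁻⁴ /M/s, then competes with dimerisation, with constant 3.3 × 10⁻⁴ /M/s, and this gives 0.372, the coupling ratio: second intermediate lost to target over second intermediate lost to homo product, a selectivity factor for this pair. So a share of 27.1% of the second intermediate spent should reach target.

The objection is that equal fractions are an assumption. Opening runs about as fast as release, their constants standing at a ratio of 0.933, but the opening is reversible and tops out at 82.5% of the substrate, which lowers the ratio. Second intermediate also eats itself, which raises it. These pull in opposite directions, so we keep 0.372.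

A second objection is stronger: a share is not an amount. In amber we assume the cold hours are lost, which leaves 4.00 h at 5 °C, and in that time 72.2% of the partner's own charge is released. Not every bit of that is spent. At half of the released level, the dimerisation half-life is 4.24 h, about the warm time, so we count half of the release as spent. That gives 10.8% for amber, and grey has the same warm hours.

For the warm flasks we go no further than direction. A substrate feed should lower the ratio in violet and blue, and a partner feed should raise it in ochre. But ochre's late release costs progress, which the ratio does not measure, so we cannot rank ochre against green by hand.

The forecast names green, with green at 29% (26% to 32%), ochre at 26.8%, blue at 20.7%, violet at 20.1%, grey at 12% and amber at 11.9%. Its ground for the feeds reads: “Slow substrate feed leaves the second intermediate to dimerise while open intermediate is scarce”.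

The simulation gives green as best, at 29.3%, then ochre 27.3%, violet 20.3%, blue 20.3%, grey 11.9% and amber 11.8%.

Amber's neighbour has 0.069 M of partner, 0.276 equiv against substrate, with the other charges and the time held. Its coupling ratio is 1.48 against 0.372 for amber. Amber ends with homo product at 0.0360 M, and its target over the second intermediate spent on homo product reads 0.409. The neighbour ends with target at 4.18% and homo product at 0.00333 M, and the same quotient reads 1.57.

All constants come from no measurement; the rest is arithmetic.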